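**Retrosynthetic overview**
1. Ester C–O bond last: a lipase acylates only the primary OH of diol 17 with linoleic acid 18, leaving the tertiary OH and the indole N–H free.
2. C6–prenyl bond by Stille coupling on aryl bromide 14, then removal of the N-sulfonyl group.
3. CH2OH from periodate cleavage and reduction of a terminal 1,2-diol (triol 12); CMe2OH from Mukaiyama hydration of an isopropenyl group (diol 10).
4. The stereocentre: copper-catalysed anti opening of (2S,3S)-epoxy alcohol 8 by an isopropenyl nucleophile; 8 comes from Sharpless asymmetric epoxidation of (E)-allylic alcohol 6, made from aldehyde 1.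
5. Rings: the indole is bought intact; the only ring formed is the oxirane (step 4), which is opened again in step 5.

Assumption: the single stereocentre of the target is (R), as read from the SMILES; "tosyl" (Ts) means 4-methylbenzenesulfonyl throughout.

**Route**

Step 1
Reactants: 1 6-bromo-1H-indole-3-carbaldehyde; 2 4-methylbenzenesulfonyl chloride
Product: 3 6-bromo-1-tosyl-1H-indole-3-carbaldehyde
Conditions: Et3N, DMAP (cat.), CH2Cl2, 0 °C to rt
Reagents that add atoms: 4-methylbenzenesulfonyl chloride, Cc1ccc(cc1)S(Cl)(=O)=O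
Why: N-sulfonylation of the acidic N–H of the 3-formylindole; the electron-withdrawing sulfonyl group later keeps the indolylic epoxide from ionising.

Step 2
Reactants: 3 6-bromo-1-tosyl-1H-indole-3-carbaldehyde; 4 ethyl (triphenylphosphoranylidene)acetate
Product: 5 ethyl (2E)-3-(6-bromo-1-tosyl-1H-indol-3-yl)prop-2-enoate
Conditions: toluene, 80 °C
Reagents that add atoms: ethyl (triphenylphosphoranylidene)acetate, CCOC(=O)C=P(c1ccccc1)(c1ccccc1)c1ccccc1
Why: Wittig olefination with a stabilised ylide gives the (E)-enoate selectively and needs no base that could attack the sulfonamide.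

Step 3
Reactants: 5 ethyl (2E)-3-(6-bromo-1-tosyl-1H-indol-3-yl)prop-2-enoate
Product: 6 (2E)-3-(6-bromo-1-tosyl-1H-indol-3-yl)prop-2-en-1-ol
Conditions: i-Bu2AlH (2.5 equiv), CH2Cl2, −78 °C; aq. potassium sodium tartrate
Reagents that add atoms: none
Why: 1,2-reduction of the enoate to the allylic alcohol by the aluminium hydride at low temperature leaves the aryl bromide, the alkene geometry and the sulfonamide untouched.

Step 4
Reactants: 6 (2E)-3-(6-bromo-1-tosyl-1H-indol-3-yl)prop-2-en-1-ol; 7 tert-butyl hydroperoxide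
Product: 8 [(2S,3S)-3-(6-bromo-1-tosyl-1H-indol-3-yl)oxiran-2-yl]methanol
Conditions: Ti(OiPr)4 (10 mol%), L-(+)-diethyl tartrate (12 mol%), 4 Å MS, CH2Cl2, −20 °C
Reagents that add atoms: tert-butyl hydroperoxide, CC(C)(C)OO
Why: Katsuki–Sharpless asymmetric epoxidation; the titanium/L-(+)-tartrate catalyst delivers oxygen to one face of the (E)-allylic alcohol and sets both C2 and C3 as (S), as it does for cinnamyl alcohol (typically above 95% ee).

Step 5
Reactants: 8 [(2S,3S)-3-(6-bromo-1-tosyl-1H-indol-3-yl)oxiran-2-yl]methanol; 9 isopropenylmagnesium bromide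
Product: 10 (2R,3R)-3-(6-bromo-1-tosyl-1H-indol-3-yl)-4-methylpent-4-ene-1,2-diol
Conditions: 9 (4 equiv), CuI (20 mol%), THF, −40 to −10 °C; then H2O/aq. NH4Cl
Reagents that add atoms: isopropenylmagnesium bromide, CC(=C)[Mg]Br
Why: copper-catalysed SN2 opening of the 3-aryl-2,3-epoxy alcohol at the activated indolylic C3 with inversion fixes the future stereocentre; C2 is untouched (its descriptor changes only through CIP priorities), and any C2-opened 1,3-diol is inert to periodate and is removed at step 7.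

Step 6
Reactants: 10 (2R,3R)-3-(6-bromo-1-tosyl-1H-indol-3-yl)-4-methylpent-4-ene-1,2-diol; 11 dioxygen
Product: 12 (2R,3R)-3-(6-bromo-1-tosyl-1H-indol-3-yl)-4-methylpentane-1,2,4-triol
Conditions: Co(acac)2 (20 mol%), PhSiH3 (3 equiv), O2 (1 atm), THF/i-PrOH, rt
Reagents that add atoms: dioxygen, O=O
Why: Mukaiyama hydration, a radical Markovnikov hydration of the 1,1-disubstituted alkene, gives the tertiary alcohol under neutral conditions; the new carbinol carbon is not stereogenic and the neighbouring centres are not touched (no cyclic ether forms, unlike acid or mercury hydration).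

Step 7
Reactants: 12 (2R,3R)-3-(6-bromo-1-tosyl-1H-indol-3-yl)-4-methylpentane-1,2,4-triol
Product: 14 (2R)-2-(6-bromo-1-tosyl-1H-indol-3-yl)-3-methylbutane-1,3-diol, via (2S)-2-(6-bromo-1-tosyl-1H-indol-3-yl)-3-hydroxy-3-methylbutanal 13 (not isolated)
Conditions: NaIO4 (1.5 equiv), THF/pH 7 phosphate buffer, 0 °C; extract into EtOAc; then NaBH4, MeOH, −10 to 0 °C
Reagents that add atoms: none
Why: Malaprade glycol cleavage removes C1 as formaldehyde (the 1,3-related tertiary OH is not cleaved), and immediate borohydride reduction of the cold, neutral α-aryl aldehyde gives the CH2OH arm before the stereocentre can epimerise.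

Step 8
Reactants: 14 (2R)-2-(6-bromo-1-tosyl-1H-indol-3-yl)-3-methylbutane-1,3-diol; 15 tributyl(3-methylbut-2-en-1-yl)stannane
Product: 16 (2R)-3-methyl-2-[6-(3-methylbut-2-en-1-yl)-1-tosyl-1H-indol-3-yl]butane-1,3-diol
Conditions: Pd(PPh3)4 (5 mol%), DMF, 95 °C
Reagents that add atoms: tributyl(3-methylbut-2-en-1-yl)stannane, CCCC[Sn](CCCC)(CCCC)CC=C(C)C
Why: Migita–Kosugi–Stille coupling of the aryl bromide on zerovalent palladium tolerates the free diol, and reductive elimination from the prenyl–palladium intermediate at its unsubstituted terminus gives the linear prenyl arene.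

Step 9
Reactants: 16 (2R)-3-methyl-2-[6-(3-methylbut-2-en-1-yl)-1-tosyl-1H-indol-3-yl]butane-1,3-diol
Product: 17 (2R)-3-methyl-2-[6-(3-methylbut-2-en-1-yl)-1H-indol-3-yl]butane-1,3-diol
Conditions: KOH (10 equiv), MeOH/THF/H2O, 65 °C
Reagents that add atoms: none
Why: hydroxide attacks sulfur and expels the indolide (basic hydrolysis of an N-sulfonylindole); the diol, the prenyl alkene and the stereocentre, which has no acidifying group, are stable to base.

Step 10
Reactants: 17 (2R)-3-methyl-2-[6-(3-methylbut-2-en-1-yl)-1H-indol-3-yl]butane-1,3-diol; 18 linoleic acid, (9Z,12Z)-octadeca-9,12-dienoic acid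
Product: 19 (2R)-3-hydroxy-3-methyl-2-[6-(3-methylbut-2-en-1-yl)-1H-indol-3-yl]butyl (9Z,12Z)-octadeca-9,12-dienoate
Conditions: immobilised Candida antarctica lipase B (a lipase, carboxylic ester hydrolase class EC 3.1.1.3), 18 (1.5 equiv), 4 Å MS, toluene/2-methyl-2-butanol, 45 °C, argon, dark
Reagents that add atoms: linoleic acid, CCCCC/C=C\C/C=C\CCCCCCCC(=O)O
Why: lipase-catalysed esterification passes the acyl-enzyme of linoleic acid only to the unhindered primary OH (tertiary OH and indole N–H are not substrates), under neutral conditions that leave the skipped (Z,Z)-diene and the stereocentre unchanged.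

**Compound list**
1 | 6-bromo-1H-indole-3-carbaldehyde | O=Cc1c[nH]c2cc(Br)ccc12 | starting material
2 | 4-methylbenzenesulfonyl chloride | Cc1ccc(cc1)S(Cl)(=O)=O | starting material
3 | 6-bromo-1-tosyl-1H-indole-3-carbaldehyde | O=Cc1cn(S(=O)(=O)c2ccc(C)cc2)c2cc(Br)ccc12 | intermediate
4 | ethyl (triphenylphosphoranylidene)acetate | CCOC(=O)C=P(c1ccccc1)(c1ccccc1)c1ccccc1 | starting material
5 | ethyl (2E)-3-(6-bromo-1-tosyl-1H-indol-3-yl)prop-2-enoate | CCOC(=O)/C=C/c1cn(S(=O)(=O)c2ccc(C)cc2)c2cc(Br)ccc12 | intermediate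
6 | (2E)-3-(6-bromo-1-tosyl-1H-indol-3-yl)prop-2-en-1-ol | OC/C=C/c1cn(S(=O)(=O)c2ccc(C)cc2)c2cc(Br)ccc12 | intermediate
7 | tert-butyl hydroperoxide | CC(C)(C)OO | starting material
8 | [(2S,3S)-3-(6-bromo-1-tosyl-1H-indol-3-yl)oxiran-2-yl]methanol | OC[C@@H]1O[C@H]1c1cn(S(=O)(=O)c2ccc(C)cc2)c2cc(Br)ccc12 | intermediate
9 | isopropenylmagnesium bromide | CC(=C)[Mg]Br | starting material
10 | (2R,3R)-3-(6-bromo-1-tosyl-1H-indol-3-yl)-4-methylpent-4-ene-1,2-diol | OC[C@H](O)[C@H](C(C)=C)c1cn(S(=O)(=O)c2ccc(C)cc2)c2cc(Br)ccc12 | intermediate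
11 | dioxygen | O=O | starting material
12 | (2R,3R)-3-(6-bromo-1-tosyl-1H-indol-3-yl)-4-methylpentane-1,2,4-triol | OC[C@H](O)[C@H](C(C)(C)O)c1cn(S(=O)(=O)c2ccc(C)cc2)c2cc(Br)ccc12 | intermediate
13 | (2S)-2-(6-bromo-1-tosyl-1H-indol-3-yl)-3-hydroxy-3-methylbutanal | O=C[C@H](C(C)(C)O)c1cn(S(=O)(=O)c2ccc(C)cc2)c2cc(Br)ccc12 | intermediate
14 | (2R)-2-(6-bromo-1-tosyl-1H-indol-3-yl)-3-methylbutane-1,3-diol | OC[C@H](C(C)(C)O)c1cn(S(=O)(=O)c2ccc(C)cc2)c2cc(Br)ccc12 | intermediate
15 | tributyl(3-methylbut-2-en-1-yl)stannane | CCCC[Sn](CCCC)(CCCC)CC=C(C)C | starting material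
16 | (2R)-3-methyl-2-[6-(3-methylbut-2-en-1-yl)-1-tosyl-1H-indol-3-yl]butane-1,3-diol | OC[C@H](C(C)(C)O)c1cn(S(=O)(=O)c2ccc(C)cc2)c2cc(CC=C(C)C)ccc12 | intermediate
17 | (2R)-3-methyl-2-[6-(3-methylbut-2-en-1-yl)-1H-indol-3-yl]butane-1,3-diol | OC[C@H](C(C)(C)O)c1c[nH]c2cc(CC=C(C)C)ccc12 | intermediate
18 | linoleic acid, (9Z,12Z)-octadeca-9,12-dienoic acid | CCCCC/C=C\C/C=C\CCCCCCCC(=O)O | starting material
19 | (2R)-3-hydroxy-3-methyl-2-[6-(3-methylbut-2-en-1-yl)-1H-indol-3-yl]butyl (9Z,12Z)-octadeca-9,12-dienoate | CCCCC/C=C\C/C=C\CCCCCCCC(=O)OC[C@@H](c1c[nH]c2cc(CC=C(C)C)ccc12)C(C)(C)O | target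

**Step count**
Total steps: 10. Longest linear sequence: 10 steps (1 to 19).

**Steps most likely to fail, with fallbacks**

Step 5 (regioselective isopropenyl opening of the epoxy alcohol). The hindered alkenyl nucleophile may react slowly or give more C2 attack than expected. The fallback sets out from 8 and comes back at 12, so step 6 is skipped. Vinylmagnesium bromide with CuI (THF, −40 °C), the best-precedented C3-selective opening of 3-arylglycidols, gives (2R,3R)-3-(6-bromo-1-tosyl-1H-indol-3-yl)pent-4-ene-1,2-diol F3. Protection with 2,2-dimethoxypropane and PPTS gives 6-bromo-3-{(1R)-1-[(4R)-2,2-dimethyl-1,3-dioxolan-4-yl]prop-2-en-1-yl}-1-tosyl-1H-indole F4. Tsuji–Wacker oxidation (PdCl2, CuCl, O2, DMF/H2O) gives (1R)-1-(6-bromo-1-tosyl-1H-indol-3-yl)-1-[(4R)-2,2-dimethyl-1,3-dioxolan-4-yl]propan-2-one F5. MeMgBr with CeCl3 (THF, −78 °C), which adds without enolising the α-aryl ketone, gives (1R)-1-(6-bromo-1-tosyl-1H-indol-3-yl)-1-[(4R)-2,2-dimethyl-1,3-dioxolan-4-yl]-2-methylpropan-2-ol F6. Aqueous AcOH at 40 °C then removes the acetonide to give triol 12.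

Step 8 (prenyl Stille coupling). Some branched, reverse-prenyl isomer may form and be hard to separate. The fallback sets out from 14 and comes back at 16. Stille coupling with allyltributylstannane (Pd(PPh3)4, DMF, 90 °C), which has no regiochemical ambiguity, gives (2R)-3-methyl-2-[6-(prop-2-en-1-yl)-1-tosyl-1H-indol-3-yl]butane-1,3-diol F7. Olefin cross-metathesis with excess 2-methyl-2-butene (second-generation Grubbs catalyst, CH2Cl2, 40 °C) then converts the allyl group into the prenyl group of 16.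

Step 4 (Sharpless epoxidation). The indolylic epoxy alcohol may be opened by isopropoxide or tartrate on the Lewis-acidic titanium centre during the reaction. The fallback sets out from 6 and comes back at 8. Silylation (tert-butyldimethylsilyl chloride, imidazole, DMF) gives tert-butyl{[(2E)-3-(6-bromo-1-tosyl-1H-indol-3-yl)prop-2-en-1-yl]oxy}dimethylsilane F1. Shi epoxidation with the L-fructose-derived ketone catalyst (30 mol%), KHSO5 and K2CO3 in MeCN/dimethoxymethane/aqueous buffer at 0 °C (a dioxirane with no Lewis acid present) gives tert-butyl{[(2S,3S)-3-(6-bromo-1-tosyl-1H-indol-3-yl)oxiran-2-yl]methoxy}dimethylsilane F2. Tetrabutylammonium fluoride (THF, 0 °C) then frees epoxy alcohol 8.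

**Further compounds**
F1 | step 4 | tert-butyl{[(2E)-3-(6-bromo-1-tosyl-1H-indol-3-yl)prop-2-en-1-yl]oxy}dimethylsilane | CC(C)(C)[Si](C)(C)OC/C=C/c1cn(S(=O)(=O)c2ccc(C)cc2)c2cc(Br)ccc12
F2 | step 4 | tert-butyl{[(2S,3S)-3-(6-bromo-1-tosyl-1H-indol-3-yl)oxiran-2-yl]methoxy}dimethylsilane | CC(C)(C)[Si](C)(C)OC[C@@H]1O[C@H]1c1cn(S(=O)(=O)c2ccc(C)cc2)c2cc(Br)ccc12
F3 | step 5 | (2R,3R)-3-(6-bromo-1-tosyl-1H-indol-3-yl)pent-4-ene-1,2-diol | OC[C@H](O)[C@H](C=C)c1cn(S(=O)(=O)c2ccc(C)cc2)c2cc(Br)ccc12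
F4 | step 5 | 6-bromo-3-{(1R)-1-[(4R)-2,2-dimethyl-1,3-dioxolan-4-yl]prop-2-en-1-yl}-1-tosyl-1H-indole | CC1(C)OC[C@H](O1)[C@H](C=C)c1cn(S(=O)(=O)c2ccc(C)cc2)c2cc(Br)ccc12
F5 | step 5 | (1R)-1-(6-bromo-1-tosyl-1H-indol-3-yl)-1-[(4R)-2,2-dimethyl-1,3-dioxolan-4-yl]propan-2-one | CC1(C)OC[C@H](O1)[C@H](C(C)=O)c1cn(S(=O)(=O)c2ccc(C)cc2)c2cc(Br)ccc12
F6 | step 5 | (1R)-1-(6-bromo-1-tosyl-1H-indol-3-yl)-1-[(4R)-2,2-dimethyl-1,3-dioxolan-4-yl]-2-methylpropan-2-ol | CC1(C)OC[C@H](O1)[C@H](C(C)(C)O)c1cn(S(=O)(=O)c2ccc(C)cc2)c2cc(Br)ccc12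
F7 | step 8 | (2R)-3-methyl-2-[6-(prop-2-en-1-yl)-1-tosyl-1H-indol-3-yl]butane-1,3-diol | OC[C@H](C(C)(C)O)c1cn(S(=O)(=O)c2ccc(C)cc2)c2cc(CC=C)ccc12
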